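## Structural features

The target is a C40 carotenoid in which two 1,1,5-trimethylcyclohexene end rings are joined through C6 and C6′ by an all-E nonaene chain with four methyl branches (carotenoid numbering is used throughout, also for acyclic intermediates). Each ring carries two adjacent stereocentres, C2 and C3, as a trans-diequatorial diol of R,R configuration; C2 lies next to the quaternary C1, so its hydroxyl is neopentyl-like and hindered, whereas the C3 hydroxyl is ordinary. The molecule would be C2-symmetric were it not for one C3 oxygen, which is a hydrogen sulfate. The fragile parts are the undecaene chromophore (light, oxygen, strong acid, electron-transfer reagents) and the sulfate monoester, which is ionic, acid-labile and, in its free form, a strong acid beside a polyene. The real difficulty is twofold: building the trans-2,3-diol between the gem-dimethyl carbon and the C5=C6 alkene in one absolute sense, and addressing one hydroxyl out of four. The key step exploits the sequence gem-dimethyl C1, carbinol C2 and C5=C6 alkene of each ring, which is what results when a C1–C2 oxirane of an open chain is opened at C1 by its own C5=C6 alkene with formation of the C1–C6 bond.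

## Logic of the disconnections

**22 to 21.** The O–Si bonds at O2 and O2′ are the first to be restored in the backward direction, so their cleavage is the last forward operation. The hindered C2 hydroxyls stay masked while the sulfate is placed. The forward step must remove a very hindered silyl ether without harming a sulfate monoester or the polyene.

**21 to 20.** The S–O bond at O3 is cut. The sulfate is ionic and acid-sensitive, so it enters as late as possible. The gain is that 20 is C2-symmetric, so everything before it is two-directional. The demand is a monofunctionalisation of two homotopic hydroxyls, which is statistical and needs separation and recycling of 20.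

**20 to 19.** The Si–O bonds at O3 and O3′ are cut. The two oxygens of each ring carry different silyl groups, which reduces the four-hydroxyl problem to a two-hydroxyl one. The demand is that the labile silyl group on the unhindered O3 leaves while the robust one on the hindered O2 stays.

**19 to 18, and 18 to 14 plus 15.** The C7=C8 and C7′=C8′ double bonds are cut, each into a sulfonyl-stabilised C7 carbanion and a C8 aldehyde. These are the only chain double bonds next to the rings. Cutting both gives two identical C10 rings 14 and the symmetrical C20 dialdehyde 15, which brings all other chain geometry with it. The forward steps must add through C7 (not C5) of the allyl anion, give the E alkene, and eliminate without reducing the polyene.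

**14 to 13.** The Si–O bond at O2 is cut. A free C2 hydroxyl would be deprotonated and would invite silyl migration from O3 during the carbanion chemistry. The demand is silylation of a neopentyl-type alcohol.

**13 to 12.** The C1–C6 ring bond is cut, opening the carbocycle to an acyclic epoxy silyl ether. This removes the ring and turns the ring stereochemistry into the acyclic threo relationship of 12. The forward step must open the oxirane at C1, close the ring through C6, and lose the proton from C6.

**12 to 8 plus 9.** The C7–S bond is cut, giving the allylic alcohol 8 and 9. The sulfonyl group is a spectator in the cyclisation and the anion-stabilising group afterwards. The demand is allylic substitution without touching the oxirane, which is met by passing through 10 and 11.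

**8 to 7, 7 to 6, 6 to 5.** These undo an ester reduction, the O3–Si bond, and the two C–O bonds of the oxirane. Cutting the oxirane back to the alkene of 5 leaves a single stereocentre, C3, which must then direct the epoxidation to the threo isomer. The silyl group therefore goes on only after the epoxidation, so that the free hydroxyl can direct it.

**5 to 3 plus 4.** The C3–C4 bond is cut in a vinylogous aldol sense. This builds the whole ten-carbon chain, the E-enoate and the C3 stereocentre in one step from two five-carbon pieces. The demand is γ-selectivity, E geometry and attack on the Re face of 4.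

**3 to 1.** The O–Si bond of the dienol ether is cut, by way of 2, leaving a commercial ester.

## Other disconnections considered

Alternative 1: The cut is at the C2–O and C3–O bonds on a preformed carbocycle, the dearomatised dienone A1. The forward key step is a Jacobsen–Katsuki epoxidation of the distal cis alkene of A1 with [N,N′-bis(3,5-di-tert-butylsalicylidene)-1,2-cyclohexanediamine]MnCl (trivalent manganese) and NaOCl, giving the epoxy enone A2.
- In its favour: all ring carbons come from a cheap aromatic, and a cis-disubstituted conjugated alkene is the preferred substrate class for this catalyst. The C6 carbonyl later allows the ring alkene to be placed without ambiguity, because only C5 can enolise. On this last point it is better than the chosen plan, where the alkene position depends on which proton a cation loses.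
- Against it: the oxirane is cis while the target diol is trans, so C3 must be opened with inversion at a vinylogous position where SN2′ attack and elimination compete. The enone must be reduced, and C7 must then be attached to a ketone flanked by a quaternary carbon. One alkene carbon is neopentyl, which may lower rate and selectivity, and A1 can dimerise by [4+2] addition.
- Comparison: both plans set one stereocentre by catalysis and relay it to the neighbour, so they are equal on that point. Alternative 1 is oxidative and ionic at the ring, whereas the chosen plan is cationic. The count to a coupling-ready ring would be clearly higher here.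

Alternative 2: The cut is at the C3–C4 ring bond. The acyclic enone aldehyde A4, made from (R)-pantolactone A3, is closed by SmI2 (divalent samarium): the ketyl of the C3 aldehyde adds to the C4 methylene terminus of the isopropenyl ketone, giving the cyclohexanone A5.
- In its favour: C2 and the gem-dimethyl carbon come from the chiral pool with known absolute configuration, so no enantioselective catalysis is needed. On reliability of absolute configuration it is better than the chosen plan. The C6 ketone again fixes the ring alkene, and the neutral reductive conditions spare silyl ethers.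
- Against it: the new C3 stereocentre must form trans to O2 under substrate control, which a bulky, non-chelating silyl ether may or may not enforce. A4 is an epimerisable α-silyloxy aldehyde and a polymerisable enone, and takes several steps to make from A3. A5 still lacks C7, so a hindered ketone must be homologated.
- Comparison: the ring closure is a radical-anion 6-endo addition and not a cation–olefin closure. It is equal in forming one ring bond and no more. Step economy is worse, roughly five more steps to reach the stage of 14.

Alternative 3: The cut is at C14–C15 and C14′–C15′. Two molecules of the retro-C19 trienal A6 are joined by the acetylene di-Grignard reagent A7 to give the C40 acetylenic diol A8. Afterwards come acid dehydration with allylic rearrangement, partial hydrogenation of the triple bond over Pd/CaCO3 poisoned with Pb(OAc)2, and thermal Z to E isomerisation.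
- In its favour: it is two-directional like the chosen plan (equal), and it needs no C20 dialdehyde. The polyene is completed without electron-transfer reagents, which is better than a reductive sulfone elimination on that point.
- Against it: it is a chain disconnection only, so the oxygenated ring with its two stereocentres still has to be made and then extended by nine carbons. The protic acid needed for the rearrangement threatens four silyl ethers and the homoallylic oxygen, and A8 forms as carbinol epimers.
- Comparison: it complements a ring construction and does not replace one, and it would add many steps to the chosen plan.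

Key step: step 7

Assumption 1: the target is drawn as the free hydrogen sulfate; the monoester would be made and stored as a salt, and the acid form written for 21 and 22 differs from it only in the counter-ion.
Assumption 2: the (R,R)-bisphosphoramide is taken to steer the dienol ether to the Re face of 4; if the sense of induction is the opposite, its antipode is used.

Step 1
Reactants: 1 methyl 3-methylbut-2-enoate
Product: 3 tert-butyl[(1-methoxy-3-methylbuta-1,3-dien-1-yl)oxy]dimethylsilane (silyl dienol ether; ketene acetal geometry not defined), via lithium dienolate 2 (not isolated)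
Conditions: LiN(i-Pr)2, THF, −78 °C; TBSCl, DMPU, −78 °C to rt
Reagents that add atoms: tert-butyldimethylsilyl chloride, CC(C)(C)[Si](C)(C)Cl
Why: Kinetic γ-deprotonation of the enoate gives the extended enolate, which is silylated on oxygen (standard silyl dienol ether formation).

Step 2
Reactants: 3 silyl dienol ether; 4 prenal (3-methylbut-2-enal)
Product: 5 methyl (2E,5R)-5-hydroxy-3,7-dimethylocta-2,6-dienoate
Conditions: SiCl4, (R,R)-binaphthyldiamine-derived bisphosphoramide (cat.), i-Pr2NEt (cat.), CH2Cl2, −78 °C; aq. NaHCO3
Reagents that add atoms: none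
Why: Catalytic asymmetric vinylogous Mukaiyama aldol: the chiral Lewis-base-bound trichlorosilyl cation activates 4 and the dienol ether adds through its γ-carbon on the Re face, which sets the carbinol carbon (later C3) as R. The s-trans diene gives the E-enoate.

Step 3
Reactants: 5 hydroxy dienoate
Product: 6 methyl (2E,5R)-5-[(2S)-3,3-dimethyloxiran-2-yl]-5-hydroxy-3-methylpent-2-enoate (threo epoxy alcohol)
Conditions: mCPBA, NaHCO3, CH2Cl2, 0 °C
Reagents that add atoms: 3-chloroperoxybenzoic acid, OOC(=O)c1cccc(Cl)c1
Why: Hydroxyl-directed peracid epoxidation: allylic 1,3-strain from the Z-methyl group holds the carbinol hydrogen in the alkene plane, so the hydrogen-bonded peracid adds on the hydroxyl face and should give the threo (2S) oxirane. The enoate alkene is too electron-poor to react.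

Step 4
Reactants: 6 threo epoxy alcohol
Product: 7 methyl (2E,5R)-5-[(2S)-3,3-dimethyloxiran-2-yl]-3-methyl-5-(triethylsilyloxy)pent-2-enoate
Conditions: TESCl, imidazole, CH2Cl2, 0 °C
Reagents that add atoms: chlorotriethylsilane, CC[Si](CC)(CC)Cl
Why: Ordinary silylation of a secondary alcohol under mild conditions that avoid Payne rearrangement. The triethylsilyl group is chosen so that O3 can later be unmasked beside a tert-butyldimethylsilyl ether on O2.

Step 5
Reactants: 7 epoxy silyl ether ester
Product: 8 (2E,5R)-5-[(2S)-3,3-dimethyloxiran-2-yl]-3-methyl-5-(triethylsilyloxy)pent-2-en-1-ol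
Conditions: i-Bu2AlH, CH2Cl2, −78 °C; aq. potassium sodium tartrate
Reagents that add atoms: none
Why: Aluminium hydride 1,2-reduction of an α,β-unsaturated ester to the allylic alcohol; at −78 °C the trisubstituted oxirane and the silyl ether are not attacked.

Step 6
Reactants: 8 epoxy allylic alcohol; 9 sodium benzenesulfinate
Product: 12 [(2E,5R)-5-[(2S)-3,3-dimethyloxiran-2-yl]-3-methyl-5-(triethylsilyloxy)pent-2-en-1-yl]sulfonylbenzene (threo epoxy silyl ether sulfone), via allylic mesylate 10 (not isolated), via allylic bromide 11 (not isolated)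
Conditions: MsCl, Et3N, THF, −40 °C; LiBr, 0 °C; then PhSO2Na, DMF, rt
Reagents that add atoms: none
Why: Mesylation and bromide exchange under non-acidic conditions keep the oxirane intact, and the soft sulfinate then S-alkylates the primary allylic bromide by SN2 with retention of the E alkene.

Step 7
Reactants: 12 threo epoxy silyl ether sulfone
Product: 13 (1R,6R)-2,2,4-trimethyl-3-[(phenylsulfonyl)methyl]-6-(triethylsilyloxy)cyclohex-3-en-1-ol [(2R,3R)-2-hydroxy-3-(triethylsilyloxy)-β-cyclogeranyl phenyl sulfone]
Conditions: SnCl4 (1.1 equiv), CH2Cl2, −78 °C; cold aq. NaHCO3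
Reagents that add atoms: none
Why: SnCl4 binds the oxirane oxygen and the C1–O bond stretches toward the tertiary carbon; the C5=C6 π bond attacks C1 anti to the departing oxygen in a chair in which O2, the C3 silyloxy group and C7 are all equatorial, forming C1–C6 and a tertiary cation at C5 that loses the axial H6 to give the tetrasubstituted alkene, the tin alkoxide being hydrolysed on work-up. The closest known reaction type is the Lewis-acid cyclisation of 6,7-epoxygeranyl esters to 2-hydroxycyclogeranyl rings, together with the acid cyclisation of geranyl phenyl sulfone. The ring closes in a 6-endo-trig mode at the alkene, with the breaking C1–O bond outside the new ring. No stereocentre is created: C2–O is never broken and C3 is untouched, so the (2S,3R) threo chain maps onto the (2R,3R) trans ring, the descriptor at C2 changing only through the priority rules. Three selectivities are needed: opening at C1 and not C2, which the tertiary centre secures; capture by the alkene and not by the sulfonyl or silyloxy oxygens or by hydride shift, helped by the preorganised chair and the weak basicity of those oxygens; and proton loss toward C6 and not toward C4 or the methyl group. For the last point no proton scavenger is added, so that the acid set free can return a less substituted alkene to the C5 cation and drain it to the tetrasubstituted isomer, while the C4 hydrogens are inductively deactivated by O3. Capture of the cation by O2 as a 2,5-oxygen bridge is disfavoured because the trans C3 silyloxy group would sit endo against a C1 methyl group.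

Step 8
Reactants: 13 hydroxy silyl ether sulfone
Product: 14 (2R,3R)-2-(tert-butyldimethylsilyloxy)-3-(triethylsilyloxy)-β-cyclogeranyl phenyl sulfone
Conditions: TBSOTf, 2,6-lutidine, CH2Cl2, 0 °C to rt
Reagents that add atoms: tert-butyldimethylsilyl trifluoromethanesulfonate, CC(C)(C)[Si](C)(C)OS(=O)(=O)C(F)(F)F
Why: Silylation with a silyl triflate, which is reactive enough for the neopentyl-type C2 hydroxyl; blocking it prevents alkoxide formation and silyl migration in the carbanion step.

Step 9
Reactants: 14 bis-silylated sulfone (2.3 equiv); 15 crocetindialdehyde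
Product: 18 (2R,3R,2′R,3′R)-8,8′-bis(benzoyloxy)-2,2′-bis(tert-butyldimethylsilyloxy)-7,7′-bis(phenylsulfonyl)-3,3′-bis(triethylsilyloxy)-7,8,7′,8′-tetrahydro-β,β-carotene (mixture of diastereomers at C7 C8 C7′ C8′), via lithiated sulfone 16 (not isolated), via dilithium dialkoxide 17 (not isolated)
Conditions: n-BuLi, THF, −78 °C; 15, THF, −78 °C; BzCl, −78 to 0 °C
Reagents that add atoms: benzoyl chloride, O=C(Cl)c1ccccc1
Why: First half of a two-directional Julia–Lythgoe olefination: the sulfonyl-stabilised allyl anion adds through C7 to both aldehyde groups, and benzoylation in the flask stops retro-addition. The four new stereocentres are erased in step 10.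

Step 10
Reactants: 18 bis(β-benzoyloxy sulfone)
Product: 19 (2R,3R,2′R,3′R)-2,2′-bis(tert-butyldimethylsilyloxy)-3,3′-bis(triethylsilyloxy)-β,β-carotene
Conditions: SmI2 (titrated to a persistent blue end point), THF/DMPU, −78 °C, dark
Reagents that add atoms: none
Why: Reductive elimination of the Julia–Lythgoe olefination: electron transfer cleaves the allylic sulfone or the polyene-allylic benzoate, and the resulting β-substituted anion expels the other group to give the E C7=C8 bond. Any hindered 7Z isomer should equilibrate thermally to all-E.

Step 11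
Reactants: 19 tetrakis-silyl ether
Product: 20 (2R,3R,2′R,3′R)-2,2′-bis(tert-butyldimethylsilyloxy)-β,β-carotene-3,3′-diol
Conditions: PPTS (cat.), MeOH/CH2Cl2, 0 °C, dark
Reagents that add atoms: none
Why: Selective silyl ether cleavage: mild acid methanolysis removes the triethylsilyl groups on the unhindered O3 and O3′ far faster than the tert-butyldimethylsilyl groups on the neopentyl O2 and O2′.

Step 12
Reactants: 20 3,3′-diol
Product: 21 (2R,3R,2′R,3′R)-2,2′-bis(tert-butyldimethylsilyloxy)-3′-hydroxy-β,β-caroten-3-yl hydrogen sulfate (handled as its pyridinium or sodium salt)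
Conditions: SO3·pyridine (1 equiv), pyridine/DMF, 0 °C; aq. NaHCO3; chromatography, recovered 20 recycled
Reagents that add atoms: sulfur trioxide–pyridine complex, [O-]S(=O)(=O)[n+]1ccccc1
Why: O-Sulfation with a sulfur trioxide amine complex: the alcohol oxygen attacks the sulfur of the zwitterionic adduct and pyridine is released. Only the two homotopic C3 hydroxyls are free, so the sole issue is mono versus double reaction, handled by limiting the reagent.

Step 13
Reactants: 21 mono-sulfate bis-silyl ether
Product: 22 (2R,3R,2′R,3′R)-2,2′,3′-trihydroxy-β,β-caroten-3-yl hydrogen sulfate (target)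
Conditions: Bu4NF, THF, 0 °C to rt, dark; cold cation exchange
Reagents that add atoms: none
Why: Fluoride-mediated desilylation cleaves the two hindered silyl ethers; a sulfate monoester anion is inert to fluoride and to the mild basicity of the medium.

Compound list

1 | methyl 3-methylbut-2-enoate | COC(=O)C=C(C)C | starting material
2 | lithium 1-methoxy-3-methylbuta-1,3-dien-1-olate | COC(=CC(C)=C)O[Li] | intermediate (not isolated)
3 | tert-butyl[(1-methoxy-3-methylbuta-1,3-dien-1-yl)oxy]dimethylsilane | COC(=CC(C)=C)O[Si](C)(C)C(C)(C)C | intermediate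
4 | prenal (3-methylbut-2-enal) | CC(C)=CC=O | starting material
5 | methyl (2E,5R)-5-hydroxy-3,7-dimethylocta-2,6-dienoate | CC(C)=C[C@H](O)C/C(C)=C/C(=O)OC | intermediate
6 | methyl (2E,5R)-5-[(2S)-3,3-dimethyloxiran-2-yl]-5-hydroxy-3-methylpent-2-enoate | CC1(C)O[C@H]1[C@H](O)C/C(C)=C/C(=O)OC | intermediate
7 | methyl (2E,5R)-5-[(2S)-3,3-dimethyloxiran-2-yl]-3-methyl-5-(triethylsilyloxy)pent-2-enoate | CC1(C)O[C@H]1[C@H](O[Si](CC)(CC)CC)C/C(C)=C/C(=O)OC | intermediate
8 | (2E,5R)-5-[(2S)-3,3-dimethyloxiran-2-yl]-3-methyl-5-(triethylsilyloxy)pent-2-en-1-ol | CC1(C)O[C@H]1[C@H](O[Si](CC)(CC)CC)C/C(C)=C/CO | intermediate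
9 | sodium benzenesulfinate | [Na+].[O-]S(=O)c1ccccc1 | starting material
10 | methanesulfonate of 8 | CC1(C)O[C@H]1[C@H](O[Si](CC)(CC)CC)C/C(C)=C/COS(C)(=O)=O | intermediate (not isolated)
11 | allylic bromide from 8 | CC1(C)O[C@H]1[C@H](O[Si](CC)(CC)CC)C/C(C)=C/CBr | intermediate (not isolated)
12 | [(2E,5R)-5-[(2S)-3,3-dimethyloxiran-2-yl]-3-methyl-5-(triethylsilyloxy)pent-2-en-1-yl]sulfonylbenzene | CC1(C)O[C@H]1[C@H](O[Si](CC)(CC)CC)C/C(C)=C/CS(=O)(=O)c1ccccc1 | intermediate (key-step precursor)
13 | (1R,6R)-2,2,4-trimethyl-3-[(phenylsulfonyl)methyl]-6-(triethylsilyloxy)cyclohex-3-en-1-ol | CC1=C(CS(=O)(=O)c2ccccc2)C(C)(C)[C@@H](O)[C@H](O[Si](CC)(CC)CC)C1 | intermediate (key-step product)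
14 | (2R,3R)-2-(tert-butyldimethylsilyloxy)-3-(triethylsilyloxy)-β-cyclogeranyl phenyl sulfone | CC1=C(CS(=O)(=O)c2ccccc2)C(C)(C)[C@@H](O[Si](C)(C)C(C)(C)C)[C@H](O[Si](CC)(CC)CC)C1 | intermediate
15 | crocetindialdehyde | O=C/C(C)=C/C=C/C(C)=C/C=C/C=C(C)/C=C/C=C(C)/C=O | starting material
16 | C7-lithio derivative of 14 | CC1=C(C([Li])S(=O)(=O)c2ccccc2)C(C)(C)[C@@H](O[Si](C)(C)C(C)(C)C)[C@H](O[Si](CC)(CC)CC)C1 | intermediate (not isolated)
17 | dilithium 8,8′-dialkoxide of the bis-adduct of 16 and 15 | CC1=C(C(S(=O)(=O)c2ccccc2)C(O[Li])/C(C)=C/C=C/C(C)=C/C=C/C=C(C)/C=C/C=C(C)/C(O[Li])C(S(=O)(=O)c2ccccc2)C2=C(C)C[C@@H](O[Si](CC)(CC)CC)[C@H](O[Si](C)(C)C(C)(C)C)C2(C)C)C(C)(C)[C@@H](O[Si](C)(C)C(C)(C)C)[C@H](O[Si](CC)(CC)CC)C1 | intermediate (not isolated)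
18 | (2R,3R,2′R,3′R)-8,8′-bis(benzoyloxy)-2,2′-bis(tert-butyldimethylsilyloxy)-7,7′-bis(phenylsulfonyl)-3,3′-bis(triethylsilyloxy)-7,8,7′,8′-tetrahydro-β,β-carotene | CC1=C(C(S(=O)(=O)c2ccccc2)C(OC(=O)c2ccccc2)/C(C)=C/C=C/C(C)=C/C=C/C=C(C)/C=C/C=C(C)/C(OC(=O)c2ccccc2)C(S(=O)(=O)c2ccccc2)C2=C(C)C[C@@H](O[Si](CC)(CC)CC)[C@H](O[Si](C)(C)C(C)(C)C)C2(C)C)C(C)(C)[C@@H](O[Si](C)(C)C(C)(C)C)[C@H](O[Si](CC)(CC)CC)C1 | intermediate
19 | (2R,3R,2′R,3′R)-2,2′-bis(tert-butyldimethylsilyloxy)-3,3′-bis(triethylsilyloxy)-β,β-carotene | CC1=C(/C=C/C(C)=C/C=C/C(C)=C/C=C/C=C(C)/C=C/C=C(C)/C=C/C2=C(C)C[C@@H](O[Si](CC)(CC)CC)[C@H](O[Si](C)(C)C(C)(C)C)C2(C)C)C(C)(C)[C@@H](O[Si](C)(C)C(C)(C)C)[C@H](O[Si](CC)(CC)CC)C1 | intermediate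
20 | (2R,3R,2′R,3′R)-2,2′-bis(tert-butyldimethylsilyloxy)-β,β-carotene-3,3′-diol | CC1=C(/C=C/C(C)=C/C=C/C(C)=C/C=C/C=C(C)/C=C/C=C(C)/C=C/C2=C(C)C[C@@H](O)[C@H](O[Si](C)(C)C(C)(C)C)C2(C)C)C(C)(C)[C@@H](O[Si](C)(C)C(C)(C)C)[C@H](O)C1 | intermediate
21 | (2R,3R,2′R,3′R)-2,2′-bis(tert-butyldimethylsilyloxy)-3′-hydroxy-β,β-caroten-3-yl hydrogen sulfate | CC1=C(/C=C/C(C)=C/C=C/C(C)=C/C=C/C=C(C)/C=C/C=C(C)/C=C/C2=C(C)C[C@@H](OS(=O)(=O)O)[C@H](O[Si](C)(C)C(C)(C)C)C2(C)C)C(C)(C)[C@@H](O[Si](C)(C)C(C)(C)C)[C@H](O)C1 | intermediate
22 | (2R,3R,2′R,3′R)-2,2′,3′-trihydroxy-β,β-caroten-3-yl hydrogen sulfate | CC1=C(/C=C/C(C)=C/C=C/C(C)=C/C=C/C=C(C)/C=C/C=C(C)/C=C/C2=C(C)C[C@@H](OS(=O)(=O)O)[C@H](O)C2(C)C)C(C)(C)[C@@H](O)[C@H](O)C1 | target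

Total step count: 13. Longest linear sequence: 13 steps (1 to 22); 4, 9 and 15 enter at steps 2, 6 and 9.

Steps least certain to work

**Step 7 (key step).** The likeliest failure is loss of the wrong proton from the C5 cation (toward C4 or the methyl group), because the C6 hydrogen is the most hindered of the three and simple epoxygeranyl esters tend to give the less substituted alkenes under kinetic control. Capture of the cation by O2, and partial loss of the triethylsilyl group to the acid set free, are secondary risks.

The fallback sets out from 12 and returns at 19. The ring alkene is no longer fought at the C10 stage but corrected at the end by the base-mediated shift that turns hydroxylated ε-end groups of carotenoids into β-end groups. The cyclisation of 12 is run with 2,6-di-tert-butylpyridine present, so that the kinetic, non-conjugated ring isomer is the product, drawn as the Δ4 sulfone F1. TBSOTf with 2,6-lutidine then gives the bis-silyl ether F2. The operations of steps 9 and 10 with 15 give the bis-benzoate F3 and then the silylated ε,ε-carotenoid F4. Bu4NF gives the ε,ε-tetrol F5. KOH in DMSO at about 80 °C deprotonates the doubly allylic C6 and reprotonates at C4, moving both ring double bonds into conjugation to give the β,β-tetrol F6; the free alkoxide at C3 cannot leave, which is why this is done after desilylation. TESCl with imidazole at low temperature silylates the unhindered O3 and O3′ to give the 3,3′-bis(triethylsilyl) ether F7, and TBSOTf then gives 19.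

**Step 2.** Facial selectivity or γ-selectivity may be poor with a β,β-disubstituted enal, and the allylic trichlorosilyl aldolate may ionise under the strong Lewis acid and lose configuration.

The fallback sets out from 3 and 4 and returns at 5. The stereocentre is set by ketone reduction and not by the C–C bond formation. A BF3·OEt2-promoted vinylogous Mukaiyama aldol gives the racemic hydroxy ester F8. MnO2 oxidises the allylic alcohol to the keto ester F9. A Corey–Bakshi–Shibata reduction with the (S)-methyl oxazaborolidine and catecholborane at −78 °C, the alkenyl group acting as the large substituent, should then give 5.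

**Step 10.** Excess SmI2 may reduce the newly formed undecaene, or the elimination may stop after one end. Both arise because the polyene itself accepts electrons at potentials close to those needed for the elimination.

The fallback sets out from 18 and returns at 19 without an electron-transfer reagent. DBU eliminates benzoic acid from both ends (E1cB through the acidic C7 hydrogen) to give the bis(vinyl sulfone) F10. Pd(acac)2-catalysed hydride transfer from n-BuMgCl in THF then replaces each sulfonyl group by hydrogen, and gentle warming in the dark equilibrates any Z isomer.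

**Step 12.** Double sulfation and loss of material on separating three species of very different polarity, two of them ionic, are the main risks; the outcome is statistical at best.

The fallback sets out from 20 and returns at 21. The sulfate is introduced as a neutral diester that can be chromatographed on silica. 2,2,2-Trichloroethyl chlorosulfate with DMAP and Et3N in CH2Cl2 gives the mono(trichloroethyl sulfate) F11, separable from 20 and from the bis-adduct. Zn dust with HCO2NH4 in MeOH then removes the trichloroethyl group by reductive fragmentation and gives 21 as its ammonium salt.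

Further compounds

F1 | step 7 | (2R,3R,6R)-2-hydroxy-3-(triethylsilyloxy)-α-cyclogeranyl phenyl sulfone, the C4=C5 alkene isomer of 13 (carotenoid locants) | CC1=C[C@@H](O[Si](CC)(CC)CC)[C@H](O)C(C)(C)[C@@H]1CS(=O)(=O)c1ccccc1
F2 | step 7 | O2-tert-butyldimethylsilyl ether of F1 | CC1=C[C@@H](O[Si](CC)(CC)CC)[C@H](O[Si](C)(C)C(C)(C)C)C(C)(C)[C@@H]1CS(=O)(=O)c1ccccc1
F3 | step 7 | bis(β-benzoyloxy sulfone) from F2 and 15 (mixture at C7 C8 C7′ C8′) | CC1=C[C@@H](O[Si](CC)(CC)CC)[C@H](O[Si](C)(C)C(C)(C)C)C(C)(C)[C@@H]1C(S(=O)(=O)c1ccccc1)C(OC(=O)c1ccccc1)/C(C)=C/C=C/C(C)=C/C=C/C=C(C)/C=C/C=C(C)/C(OC(=O)c1ccccc1)C(S(=O)(=O)c1ccccc1)[C@@H]1C(C)=C[C@@H](O[Si](CC)(CC)CC)[C@H](O[Si](C)(C)C(C)(C)C)C1(C)C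
F4 | step 7 | (2R,3R,6R,2′R,3′R,6′R)-2,2′-bis(tert-butyldimethylsilyloxy)-3,3′-bis(triethylsilyloxy)-ε,ε-carotene | CC1=C[C@@H](O[Si](CC)(CC)CC)[C@H](O[Si](C)(C)C(C)(C)C)C(C)(C)[C@@H]1/C=C/C(C)=C/C=C/C(C)=C/C=C/C=C(C)/C=C/C=C(C)/C=C/[C@@H]1C(C)=C[C@@H](O[Si](CC)(CC)CC)[C@H](O[Si](C)(C)C(C)(C)C)C1(C)C
F5 | step 7 | (2R,3R,6R,2′R,3′R,6′R)-ε,ε-carotene-2,3,2′,3′-tetrol | CC1=C[C@@H](O)[C@H](O)C(C)(C)[C@@H]1/C=C/C(C)=C/C=C/C(C)=C/C=C/C=C(C)/C=C/C=C(C)/C=C/[C@@H]1C(C)=C[C@@H](O)[C@H](O)C1(C)C
F6 | step 7 | (2R,3R,2′R,3′R)-β,β-carotene-2,3,2′,3′-tetrol | CC1=C(/C=C/C(C)=C/C=C/C(C)=C/C=C/C=C(C)/C=C/C=C(C)/C=C/C2=C(C)C[C@@H](O)[C@H](O)C2(C)C)C(C)(C)[C@@H](O)[C@H](O)C1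
F7 | step 7 | (2R,3R,2′R,3′R)-3,3′-bis(triethylsilyloxy)-β,β-carotene-2,2′-diol | CC1=C(/C=C/C(C)=C/C=C/C(C)=C/C=C/C=C(C)/C=C/C=C(C)/C=C/C2=C(C)C[C@@H](O[Si](CC)(CC)CC)[C@H](O)C2(C)C)C(C)(C)[C@@H](O)[C@H](O[Si](CC)(CC)CC)C1
F8 | step 2 | racemic methyl (2E)-5-hydroxy-3,7-dimethylocta-2,6-dienoate | CC(C)=CC(O)C/C(C)=C/C(=O)OC
F9 | step 2 | methyl (2E)-3,7-dimethyl-5-oxoocta-2,6-dienoate | CC(C)=CC(=O)C/C(C)=C/C(=O)OC
F10 | step 10 | 7,7′-bis(phenylsulfonyl) derivative of 19 (C7=C8 and C7′=C8′ geometry not defined) | CC1=C(C(S(=O)(=O)c2ccccc2)=C/C(C)=C/C=C/C(C)=C/C=C/C=C(C)/C=C/C=C(C)/C=C(S(=O)(=O)c2ccccc2)C2=C(C)C[C@@H](O[Si](CC)(CC)CC)[C@H](O[Si](C)(C)C(C)(C)C)C2(C)C)C(C)(C)[C@@H](O[Si](C)(C)C(C)(C)C)[C@H](O[Si](CC)(CC)CC)C1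
F11 | step 12 | 2,2,2-trichloroethyl sulfate diester of 20 at O3 | CC1=C(/C=C/C(C)=C/C=C/C(C)=C/C=C/C=C(C)/C=C/C=C(C)/C=C/C2=C(C)C[C@@H](OS(=O)(=O)OCC(Cl)(Cl)Cl)[C@H](O[Si](C)(C)C(C)(C)C)C2(C)C)C(C)(C)[C@@H](O[Si](C)(C)C(C)(C)C)[C@H](O)C1
A1 | alternative 1 | 2,6,6-trimethylcyclohexa-2,4-dien-1-one | CC1=CC=CC(C)(C)C1=O
A2 | alternative 1 | (4S,5R)-4,5-epoxy-2,6,6-trimethylcyclohex-2-en-1-one | O=C1C(C)=C[C@@H]2O[C@@H]2C1(C)C
A3 | alternative 2 | (R)-pantolactone | CC1(C)COC(=O)[C@@H]1O
A4 | alternative 2 | (2R)-2-(tert-butyldimethylsilyloxy)-3,3,5-trimethyl-4-oxohex-5-enal | O=C[C@H](O[Si](C)(C)C(C)(C)C)C(C)(C)C(=O)C(C)=C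
A5 | alternative 2 | (3R,4R)-3-(tert-butyldimethylsilyloxy)-4-hydroxy-2,2,6-trimethylcyclohexanone (C6 methyl epimers) | CC1C(=O)C(C)(C)[C@@H](O[Si](C)(C)C(C)(C)C)[C@H](O)C1
A6 | alternative 3 | (2E,4E,6E)-8-[(4R,5R)-4,5-bis(tert-butyldimethylsilyloxy)-2,6,6-trimethylcyclohex-1-en-1-yl]-2,6-dimethylocta-2,4,6-trienal | CC1=C(C/C=C(C)/C=C/C=C(C)/C=O)C(C)(C)[C@@H](O[Si](C)(C)C(C)(C)C)[C@H](O[Si](C)(C)C(C)(C)C)C1
A7 | alternative 3 | ethyne-1,2-diylbis(magnesium bromide) | Br[Mg]C#C[Mg]Br
A8 | alternative 3 | C40 acetylenic 14,14′-diol, tetrakis(tert-butyldimethylsilyl) ether (epimers at C14 and C14′) | CC1=C(C/C=C(C)/C=C/C=C(C)/C(O)C#CC(O)/C(C)=C/C=C/C(C)=C/CC2=C(C)C[C@@H](O[Si](C)(C)C(C)(C)C)[C@H](O[Si](C)(C)C(C)(C)C)C2(C)C)C(C)(C)[C@@H](O[Si](C)(C)C(C)(C)C)[C@H](O[Si](C)(C)C(C)(C)C)C1
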